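The (8Z)-trisubstituted olefin is hidden in a ring: C7, C8 (with its methyl), C9, C10 (with its methyl) and C11 are built as a six-membered α,β-unsaturated lactone, and a ring of that size forces C7 and C10 onto the same side of the endocyclic C8=C9 bond. One ring-closing metathesis of the methacrylate of (R)-2-methylbut-3-en-1-ol forms that bond and the ring together, leaving a masked (Z)-enal at C7 and a masked alcohol at C11. Reduction, Wittig extension, crotylboration and a second metathesis give the C1–C11 lactone iodide. It is joined at C11–C12 by Negishi coupling to a C12–C24 dienyl iodide made by crotylboration and an Evans aldol.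

Key step: step 5

Remark: atoms are numbered from the lactone carbonyl (C1) to the carboxyl carbon (C24). The SMILES is read as 4S,5R (methyl and side chain trans on the lactone), 10S, 16S, 18R, 19R, 20R, with 8Z and all other chain olefins E; the route is designed for exactly this isomer. The crotylborane 18 is thermally labile, so step 10 is run at −78 °C directly before each of its two uses (steps 11 and 18) and is counted once.

Step 1
Reactants: 1 methyl (S)-3-hydroxy-2-methylpropanoate
Product: 2 methyl (S)-3-[(tert-butyldimethylsilyl)oxy]-2-methylpropanoate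
Conditions: TBSCl, imidazole, CH2Cl2, 0 → 25 °C
Reagents that add atoms: tert-butyldimethylsilyl chloride, CC(C)(C)[Si](C)(C)Cl
Why: Imidazole-promoted silylation of a primary alcohol, which does not touch the α-stereocentre (the future C10).

Step 2
Reactants: 2 methyl (S)-3-[(tert-butyldimethylsilyl)oxy]-2-methylpropanoate
Product: 3 (S)-3-[(tert-butyldimethylsilyl)oxy]-2-methylpropanal
Conditions: iBu2AlH (1.05 equiv), CH2Cl2, −78 °C; aq. KNaC4H4O6 (potassium sodium tartrate)
Reagents that add atoms: none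
Why: Partial ester reduction, in which the aluminium hemiacetal is stable at −78 °C and collapses to the aldehyde only on work-up, so the α-centre should not epimerise.

Step 3
Reactants: 3 (S)-3-[(tert-butyldimethylsilyl)oxy]-2-methylpropanal
Product: 4 (R)-tert-butyldimethyl[(2-methylbut-3-en-1-yl)oxy]silane
Conditions: Ph3PCH3Br, KN(SiMe3)2, THF, 0 °C; then 3, −78 → 25 °C
Reagents that add atoms: methyltriphenylphosphonium bromide, C[P+](c1ccccc1)(c1ccccc1)c1ccccc1.[Br-]
Why: Wittig methylenation with the preformed ylide at low temperature turns the aldehyde carbon into C9 faster than the α-centre can enolise; the descriptor changes to R only through the priority change.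

Step 4
Reactants: 4 (R)-tert-butyldimethyl[(2-methylbut-3-en-1-yl)oxy]silane; 5 methacryloyl chloride
Product: 7 (R)-2-methylbut-3-en-1-yl methacrylate, via (R)-2-methylbut-3-en-1-ol 6 (not isolated)
Conditions: Bu4NF, THF, 0 → 25 °C; then Et3N, DMAP (cat.), 5, 0 → 25 °C
Reagents that add atoms: none
Why: Fluoride desilylation followed by DMAP-catalysed O-acylation in the same flask, so that the volatile alcohol never has to be handled neat; the stereocentre is not involved.

Step 5
Reactants: 7 (R)-2-methylbut-3-en-1-yl methacrylate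
Product: 8 (R)-3,5-dimethyl-5,6-dihydro-2H-pyran-2-one
Conditions: second-generation Grubbs catalyst (H2IMes)(PCy3)Cl2Ru=CHPh (5 mol %), 1,4-benzoquinone (10 mol %), toluene (0.01 M), 80 °C, argon sweep
Reagents that add atoms: none
Why: The ruthenium benzylidene first exchanges with the unhindered monosubstituted vinyl group of 7, the new alkylidene adds intramolecularly to the 1,1-disubstituted methacrylate olefin in a [2+2] step, and cycloreversion of the ruthenacyclobutane releases the trisubstituted C8=C9 bond while ethene escapes. The closest known reaction type is ring-closing metathesis of methacrylates of homoallylic alcohols to 3-methyl-5,6-dihydropyran-2-ones. The one ring is closed as a six-membered lactone by olefin–olefin metathesis between the two terminal alkene carbons, so the new double bond is endocyclic. No stereocentre is created, and the olefin geometry is dictated by the ring, which cannot hold a trans double bond, so C7 and C10 must be cis (8Z). The step needs initiation at the vinyl group and not at the electron-poor methacrylate (secured by their different substitution), cyclisation instead of dimerisation (secured by dilution, heat and removal of ethene), and an untouched allylic C10 centre (secured by 1,4-benzoquinone, which intercepts ruthenium hydrides that would migrate the double bond).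

Step 6
Reactants: 8 (R)-3,5-dimethyl-5,6-dihydro-2H-pyran-2-one
Product: 9 (5R)-3,5-dimethyl-5,6-dihydro-2H-pyran-2-ol (anomer mixture)
Conditions: iBu2AlH (1.1 equiv), CH2Cl2, −78 °C; aq. KNaC4H4O6 (potassium sodium tartrate)
Reagents that add atoms: none
Why: 1,2-Reduction of the unsaturated δ-lactone stops at the lactol because the aluminium acetal does not open in the cold.

Step 7
Reactants: 9 (5R)-3,5-dimethyl-5,6-dihydro-2H-pyran-2-ol; 10 N-methoxy-N-methyl-2-(triphenylphosphoranylidene)acetamide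
Product: 12 (2E,4Z,6R)-7-hydroxy-N-methoxy-N,4,6-trimethylhepta-2,4-dienamide, via (2Z,4R)-5-hydroxy-2,4-dimethylpent-2-enal 11 (not isolated)
Conditions: 10 (1.5 equiv), toluene, 70 °C
Reagents that add atoms: none
Why: Wittig olefination of the ring-opened hydroxy enal with a stabilised ylide should give the (E)-C6=C7 bond and keep the Z geometry inherited from the ring; the amide ylide is chosen because the product is a poor oxa-Michael acceptor for the free C11 hydroxyl and reaches the aldehyde level in one later step.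

Step 8
Reactants: 12 (2E,4Z,6R)-7-hydroxy-N-methoxy-N,4,6-trimethylhepta-2,4-dienamide
Product: 13 (2E,4Z,6R)-7-iodo-N-methoxy-N,4,6-trimethylhepta-2,4-dienamide
Conditions: PPh3, imidazole, I2, CH2Cl2, 0 °C, dark (alcohol added to the preformed reagent)
Reagents that add atoms: iodine, II
Why: Appel-type iodination (Garegg–Samuelsson conditions) substitutes the primary C11 hydroxyl by SN2 at a carbon that is not a stereocentre, and preforming the phosphonium iodide keeps free iodine away from the Z-diene.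

Step 9
Reactants: 13 (2E,4Z,6R)-7-iodo-N-methoxy-N,4,6-trimethylhepta-2,4-dienamide
Product: 14 (2E,4Z,6R)-7-iodo-4,6-dimethylhepta-2,4-dienal
Conditions: iBu2AlH (1.2 equiv), THF, −78 °C; aq. KNaC4H4O6 (potassium sodium tartrate)
Reagents that add atoms: none
Why: Weinreb amide reduction stops at the chelated aluminium hemiaminal, which releases the C5 aldehyde on work-up; the primary iodide is inert at −78 °C.

Step 10
Reactants: 15 (E)-but-2-ene
Product: 18 (E)-but-2-en-1-ylbis[(1R,2S,3R,5R)-2,6,6-trimethylbicyclo[3.1.1]heptan-3-yl]borane [(E)-crotyldiisopinocampheylborane], via (E)-but-2-en-1-ylpotassium 16 (not isolated), via potassium (E)-crotyl(methoxy)diisopinocampheylborate 17 (not isolated)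
Conditions: KOtBu, nBuLi, THF, −78 → −45 °C, 15 min; (−)-Ipc2BOMe, Et2O, −78 °C; BF3·OEt2, −78 °C; cold solution used at once
Reagents that add atoms: (−)-B-methoxydiisopinocampheylborane, COB([C@@H]1C[C@@H]2C[C@H]([C@H]1C)C2(C)C)[C@@H]1C[C@@H]2C[C@H]([C@H]1C)C2(C)C
Why: Schlosser-base metalation of (E)-but-2-ene gives the (E)-crotylpotassium, which keeps its geometry below −45 °C, the borinate traps it as the ate complex, and BF3·OEt2 removes methoxide to free the (E)-crotylborane (Brown protocol), which does not scramble its geometry by 1,3-boratropic shift at −78 °C and is therefore taken cold and without work-up into the crotylboration.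

Step 11
Reactants: 14 (2E,4Z,6R)-7-iodo-4,6-dimethylhepta-2,4-dienal; 18 (E)-crotyldiisopinocampheylborane
Product: 19 (3S,4R,5E,7Z,9R)-10-iodo-3,7,9-trimethyldeca-1,5,7-trien-4-ol
Conditions: 18 (1.5 equiv, fresh solution from step 10), THF/Et2O, −78 °C; then NaBO3·4H2O, THF/H2O, 25 °C
Reagents that add atoms: none
Why: Brown crotylboration through a chair Zimmerman–Traxler transition state, in which the E-crotyl geometry gives the 4,5-anti relationship and the isopinocampheyl groups derived from (−)-Ipc2BOMe deliver the crotyl unit to the Si face of the aldehyde, setting 4S,5R under reagent control (C10 is remote); the perborate work-up spares the alkyl iodide.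

Step 12
Reactants: 19 (3S,4R,5E,7Z,9R)-10-iodo-3,7,9-trimethyldeca-1,5,7-trien-4-ol; 20 acryloyl chloride
Product: 21 (3S,4R,5E,7Z,9R)-10-iodo-3,7,9-trimethyldeca-1,5,7-trien-4-yl acrylate
Conditions: 20, iPr2NEt, CH2Cl2, −78 → 0 °C
Reagents that add atoms: none
Why: O-Acylation of the secondary allylic alcohol with an acid chloride and a hindered amine at low temperature, which leaves the stereocentres and the iodide alone.

Step 13
Reactants: 21 (3S,4R,5E,7Z,9R)-10-iodo-3,7,9-trimethyldeca-1,5,7-trien-4-yl acrylate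
Product: 22 (5S,6R)-6-[(1E,3Z,5R)-6-iodo-3,5-dimethylhexa-1,3-dien-1-yl]-5-methyl-5,6-dihydro-2H-pyran-2-one
Conditions: (H2IMes)(PCy3)Cl2Ru=CHPh (5 mol %), CH2Cl2 (0.005 M), 40 °C
Reagents that add atoms: none
Why: Ring-closing metathesis of an acrylate with a monosubstituted olefin, where the catalyst loads on the terminal vinyl group and closes the six-membered lactone, while the internal diene is a much poorer substrate and offers no competing ring of favourable size.

Step 14
Reactants: 23 (S)-3-bromo-2-methylpropan-1-ol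
Product: 24 (S)-(3-bromo-2-methylpropoxy)triethylsilane
Conditions: Et3SiCl, imidazole, CH2Cl2, 0 °C
Reagents that add atoms: chlorotriethylsilane, CC[Si](Cl)(CC)CC
Why: Silylation of a primary alcohol; the stereocentre (the future C20) is not involved.

Step 15
Reactants: 25 but-2-ynoic acid; 26 2-(trimethylsilyl)ethanol
Product: 27 2-(trimethylsilyl)ethyl but-2-ynoate
Conditions: N,N'-dicyclohexylcarbodiimide, DMAP (cat.), CH2Cl2, 0 °C
Reagents that add atoms: none
Why: Steglich esterification installs an ester that resists every later step and is removed by fluoride at the end together with the silyl ethers.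

Step 16
Reactants: 24 (S)-(3-bromo-2-methylpropoxy)triethylsilane; 27 2-(trimethylsilyl)ethyl but-2-ynoate
Product: 30 2-(trimethylsilyl)ethyl (2E,5R)-3,5-dimethyl-6-(triethylsilyloxy)hex-2-enoate, via [(2S)-2-methyl-3-(triethylsilyloxy)propyl]magnesium bromide 28 (not isolated), via [(2S)-2-methyl-3-(triethylsilyloxy)propyl]copper 29 (not isolated)
Conditions: Mg, THF, 25 → 40 °C; CuBr·SMe2, −40 °C; 27, −78 °C; MeOH then aq. NH4Cl, −78 °C
Reagents that add atoms: none
Why: Syn-carbocupration of the ynoate at −78 °C and cold protonation with retention place the new alkyl group cis to the vinyl hydrogen, which is the 22E enoate; C20 comes unchanged from 23.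

Step 17
Reactants: 30 2-(trimethylsilyl)ethyl (2E,5R)-3,5-dimethyl-6-(triethylsilyloxy)hex-2-enoate
Product: 31 2-(trimethylsilyl)ethyl (2E,5R)-3,5-dimethyl-6-oxohex-2-enoate
Conditions: (COCl)2 (4 equiv), Me2SO (8 equiv), CH2Cl2, −78 → −30 °C; Et3N, −78 → 0 °C
Reagents that add atoms: none
Why: Swern oxidation in which excess chlorodimethylsulfonium chloride cleaves the primary triethylsilyl ether and oxidises the same oxygen in one flask (the known direct oxidation of primary triethylsilyl ethers), with cold addition of the amine to avoid epimerising C20.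

Step 18
Reactants: 31 2-(trimethylsilyl)ethyl (2E,5R)-3,5-dimethyl-6-oxohex-2-enoate; 18 (E)-crotyldiisopinocampheylborane
Product: 32 2-(trimethylsilyl)ethyl (2E,5R,6R,7S)-6-hydroxy-3,5,7-trimethylnona-2,8-dienoate
Conditions: 18 (1.5 equiv, fresh solution from step 10), THF/Et2O, −78 °C; then NaBO3·4H2O, THF/H2O, 25 °C
Reagents that add atoms: none
Why: Brown (E)-crotylboration gives the 18,19-anti pair through the chair transition state, and Si-face delivery by the reagent from (−)-Ipc2BOMe must override the weak Felkin preference of the α-methyl aldehyde to give the 19,20-anti relationship (anti,anti triad).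

Step 19
Reactants: 32 2-(trimethylsilyl)ethyl (2E,5R,6R,7S)-6-hydroxy-3,5,7-trimethylnona-2,8-dienoate
Product: 33 2-(trimethylsilyl)ethyl (2E,5R,6R,7S)-3,5,7-trimethyl-6-(triethylsilyloxy)nona-2,8-dienoate
Conditions: Et3SiOTf, 2,6-lutidine, CH2Cl2, −78 °C
Reagents that add atoms: triethylsilyl trifluoromethanesulfonate, CC[Si](CC)(CC)OS(=O)(=O)C(F)(F)F
Why: Silyl triflate silylation of a hindered secondary alcohol; the triethylsilyl ether is chosen because it comes off easily at the end.

Step 20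
Reactants: 33 2-(trimethylsilyl)ethyl (2E,5R,6R,7S)-3,5,7-trimethyl-6-(triethylsilyloxy)nona-2,8-dienoate
Product: 35 2-(trimethylsilyl)ethyl (2E,5R,6R,7R)-3,5,7-trimethyl-8-oxo-6-(triethylsilyloxy)oct-2-enoate, via terminal-olefin ozonide 34 (not isolated)
Conditions: O3, CH2Cl2, −78 °C, Sudan Red 7B end point; PPh3, −78 → 25 °C
Reagents that add atoms: ozone, [O-][O+]=O
Why: Ozonolysis with an indicator end point cleaves the electron-rich monosubstituted olefin well before the electron-poor conjugated ester olefin, giving the C17 aldehyde without touching C18.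

Step 21
Reactants: 36 but-3-enoic acid; 37 (R)-4-benzyloxazolidin-2-one
Product: 39 (R)-4-benzyl-3-(but-3-enoyl)oxazolidin-2-one, via but-3-enoic pivalic anhydride 38 (not isolated)
Conditions: pivaloyl chloride, Et3N, THF, −20 °C; then LiCl, 37, −20 → 25 °C
Reagents that add atoms: none
Why: N-Acylation through the mixed pivalic anhydride with LiCl activation is mild enough to keep the β,γ-double bond out of conjugation.

Step 22
Reactants: 39 (R)-4-benzyl-3-(but-3-enoyl)oxazolidin-2-one; 40 methacrolein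
Product: 41 (R)-4-benzyl-3-[(3E)-4-methyl-5-oxopent-3-enoyl]oxazolidin-2-one
Conditions: 40 (10 equiv), (H2IMes)(PCy3)Cl2Ru=CHPh (5 mol %), 1,4-benzoquinone (10 mol %), CH2Cl2, 40 °C
Reagents that add atoms: none
Why: Cross-metathesis of an unhindered terminal olefin with excess methacrolein gives the trisubstituted (E)-enal, the 14E olefin, under thermodynamic control, and benzoquinone suppresses hydride-induced migration of the olefin into conjugation with the imide.

Step 23
Reactants: 41 (R)-4-benzyl-3-[(3E)-4-methyl-5-oxopent-3-enoyl]oxazolidin-2-one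
Product: 42 (R)-4-benzyl-3-[(3E,5E)-6-iodo-4-methylhexa-3,5-dienoyl]oxazolidin-2-one
Conditions: CrCl2 (6 equiv), CHI3 (2 equiv), THF, 0 → 25 °C, dark
Reagents that add atoms: iodoform, IC(I)I
Why: Takai olefination, in which the geminal dichromium reagent adds to the aldehyde only and eliminates to the (E)-alkenyl iodide (12E); the imide is not attacked.

Step 24
Reactants: 42 (R)-4-benzyl-3-[(3E,5E)-6-iodo-4-methylhexa-3,5-dienoyl]oxazolidin-2-one; 35 2-(trimethylsilyl)ethyl (2E,5R,6R,7R)-3,5,7-trimethyl-8-oxo-6-(triethylsilyloxy)oct-2-enoate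
Product: 44 2-(trimethylsilyl)ethyl (2E,5R,6R,7S,8S,9R)-10-[(R)-4-benzyl-2-oxooxazolidin-3-yl]-8-hydroxy-9-[(1E,3E)-4-iodo-2-methylbuta-1,3-dien-1-yl]-3,5,7-trimethyl-10-oxo-6-(triethylsilyloxy)dec-2-enoate, via dibutylboron (Z)-enolate 43 (not isolated)
Conditions: Bu2BOTf, Et3N, CH2Cl2, −78 → 0 °C; 35, −78 → 0 °C; pH 7 buffer, MeOH, H2O2, 0 °C
Reagents that add atoms: none
Why: Evans syn-aldol through the Z-boron enolate and a chair transition state, in which the benzyl group of the (R)-auxiliary blocks one enolate face and so sets C16 independently of the aldehyde (boron enolates of β,γ-unsaturated imides react at the α-carbon); the C17 carbinol formed with it is oxidised later.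

Step 25
Reactants: 44 Evans aldol adduct
Product: 45 2-(trimethylsilyl)ethyl (2E,5R,6R,7S,8R,9S,10E,12E)-8-hydroxy-9-(hydroxymethyl)-13-iodo-3,5,7,11-tetramethyl-6-(triethylsilyloxy)trideca-2,10,12-trienoate
Conditions: LiBH4, MeOH (2 equiv), THF, 0 °C
Reagents that add atoms: none
Why: Reductive removal of the auxiliary turns the imide carbonyl into the C16 hydroxymethyl group; the activated imide is reduced much faster than the conjugated, β,β-disubstituted ester at 0 °C.

Step 26
Reactants: 45 diol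
Product: 46 2-(trimethylsilyl)ethyl (2E,5R,6R,7S,8R,9S,10E,12E)-9-{[(tert-butyldimethylsilyl)oxy]methyl}-8-hydroxy-13-iodo-3,5,7,11-tetramethyl-6-(triethylsilyloxy)trideca-2,10,12-trienoate
Conditions: TBSCl (1.1 equiv), imidazole, CH2Cl2, 0 °C
Reagents that add atoms: tert-butyldimethylsilyl chloride, CC(C)(C)[Si](C)(C)Cl
Why: Selective silylation of the primary hydroxyl, since the C17 hydroxyl lies between two branched carbons and reacts far more slowly.

Step 27
Reactants: 46 primary silyl ether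
Product: 47 2-(trimethylsilyl)ethyl (2E,5R,6R,7R,9S,10E,12E)-9-{[(tert-butyldimethylsilyl)oxy]methyl}-13-iodo-3,5,7,11-tetramethyl-8-oxo-6-(triethylsilyloxy)trideca-2,10,12-trienoate
Conditions: Dess–Martin periodinane, NaHCO3, CH2Cl2, 0 → 25 °C
Reagents that add atoms: none
Why: Dess–Martin oxidation under buffered, base-free conditions gives the C17 ketone without epimerising C16 or C18 and without β-elimination of the silyloxymethyl group.

Step 28
Reactants: 22 lactone iodide; 47 ketone dienyl iodide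
Product: 49 2-(trimethylsilyl)ethyl (2E,5R,6R,7R,9S,10E,12E,15S,16Z,18E)-9-{[(tert-butyldimethylsilyl)oxy]methyl}-3,5,7,11,15,17-hexamethyl-19-[(2R,3S)-3-methyl-6-oxo-3,6-dihydro-2H-pyran-2-yl]-8-oxo-6-(triethylsilyloxy)nonadeca-2,10,12,16,18-pentaenoate, via alkylzinc iodide 48 (not isolated)
Conditions: 22 (1.4 equiv), Zn dust (activated with BrCH2CH2Br and Me3SiCl), DMF, 25 °C, dark; then 47, PdCl2(dppf) (5 mol %; dppf = 1,1'-bis(diphenylphosphino)ferrocene), THF/DMF, 25 °C
Reagents that add atoms: none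
Why: Negishi coupling, in which direct zinc insertion tolerates the lactone, the primary alkylzinc iodide neither adds to nor enolises the ketone and ester, and palladium joins C11 to C12 with retention of the alkenyl iodide geometry.

Step 29
Reactants: 49 protected coupling product
Product: 50 (2E,5R,6R,7R,9S,10E,12E,15S,16Z,18E)-6-hydroxy-9-(hydroxymethyl)-3,5,7,11,15,17-hexamethyl-19-[(2R,3S)-3-methyl-6-oxo-3,6-dihydro-2H-pyran-2-yl]-8-oxononadeca-2,10,12,16,18-pentaenoic acid (CNP0298860.3)
Conditions: tris(dimethylamino)sulfonium difluorotrimethylsilicate (6 equiv), DMF, 0 → 25 °C; aq. NH4Cl/pH 6 buffer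
Reagents that add atoms: none
Why: Fluoride-induced global deprotection, in which the anhydrous, weakly basic fluoride source cleaves both silyl ethers and fragments the 2-(trimethylsilyl)ethyl ester to the acid, ethene and fluorotrimethylsilane in one operation.

Compound list
1 | methyl (S)-3-hydroxy-2-methylpropanoate | COC(=O)[C@@H](C)CO | starting material
2 | methyl (S)-3-[(tert-butyldimethylsilyl)oxy]-2-methylpropanoate | COC(=O)[C@@H](C)CO[Si](C)(C)C(C)(C)C | intermediate
3 | (S)-3-[(tert-butyldimethylsilyl)oxy]-2-methylpropanal | O=C[C@@H](C)CO[Si](C)(C)C(C)(C)C | intermediate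
4 | (R)-tert-butyldimethyl[(2-methylbut-3-en-1-yl)oxy]silane | C=C[C@@H](C)CO[Si](C)(C)C(C)(C)C | intermediate
5 | methacryloyl chloride | C=C(C)C(Cl)=O | starting material
6 | (R)-2-methylbut-3-en-1-ol | OC[C@H](C)C=C | intermediate
7 | (R)-2-methylbut-3-en-1-yl methacrylate | C=C(C)C(=O)OC[C@H](C)C=C | intermediate
8 | (R)-3,5-dimethyl-5,6-dihydro-2H-pyran-2-one | CC1=C[C@@H](C)COC1=O | intermediate
9 | (5R)-3,5-dimethyl-5,6-dihydro-2H-pyran-2-ol (anomer mixture) | CC1=C[C@@H](C)COC1O | intermediate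
10 | N-methoxy-N-methyl-2-(triphenylphosphoranylidene)acetamide | CON(C)C(=O)C=P(c1ccccc1)(c1ccccc1)c1ccccc1 | starting material
11 | (2Z,4R)-5-hydroxy-2,4-dimethylpent-2-enal | O=C/C(C)=C\[C@@H](C)CO | intermediate
12 | (2E,4Z,6R)-7-hydroxy-N-methoxy-N,4,6-trimethylhepta-2,4-dienamide | CON(C)C(=O)/C=C/C(C)=C\[C@@H](C)CO | intermediate
13 | (2E,4Z,6R)-7-iodo-N-methoxy-N,4,6-trimethylhepta-2,4-dienamide | CON(C)C(=O)/C=C/C(C)=C\[C@@H](C)CI | intermediate
14 | (2E,4Z,6R)-7-iodo-4,6-dimethylhepta-2,4-dienal | O=C/C=C/C(C)=C\[C@@H](C)CI | intermediate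
15 | (E)-but-2-ene | C/C=C/C | starting material
16 | (E)-but-2-en-1-ylpotassium | C/C=C/C[K] | intermediate
17 | potassium [(E)-but-2-en-1-yl](methoxy)bis[(1R,2S,3R,5R)-2,6,6-trimethylbicyclo[3.1.1]heptan-3-yl]borate | [K+].C/C=C/C[B-](OC)([C@@H]1C[C@@H]2C[C@H]([C@H]1C)C2(C)C)[C@@H]1C[C@@H]2C[C@H]([C@H]1C)C2(C)C | intermediate
18 | (E)-but-2-en-1-ylbis[(1R,2S,3R,5R)-2,6,6-trimethylbicyclo[3.1.1]heptan-3-yl]borane | C/C=C/CB([C@@H]1C[C@@H]2C[C@H]([C@H]1C)C2(C)C)[C@@H]1C[C@@H]2C[C@H]([C@H]1C)C2(C)C | intermediate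
19 | (3S,4R,5E,7Z,9R)-10-iodo-3,7,9-trimethyldeca-1,5,7-trien-4-ol | C=C[C@H](C)[C@H](O)/C=C/C(C)=C\[C@@H](C)CI | intermediate
20 | acryloyl chloride | C=CC(Cl)=O | starting material
21 | (3S,4R,5E,7Z,9R)-10-iodo-3,7,9-trimethyldeca-1,5,7-trien-4-yl acrylate | C=C[C@H](C)[C@H](OC(=O)C=C)/C=C/C(C)=C\[C@@H](C)CI | intermediate
22 | (5S,6R)-6-[(1E,3Z,5R)-6-iodo-3,5-dimethylhexa-1,3-dien-1-yl]-5-methyl-5,6-dihydro-2H-pyran-2-one | CC(=C/[C@@H](C)CI)/C=C/[C@H]1OC(=O)C=C[C@@H]1C | intermediate
23 | (S)-3-bromo-2-methylpropan-1-ol | OC[C@H](C)CBr | starting material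
24 | (S)-(3-bromo-2-methylpropoxy)triethylsilane | CC[Si](CC)(CC)OC[C@H](C)CBr | intermediate
25 | but-2-ynoic acid | CC#CC(=O)O | starting material
26 | 2-(trimethylsilyl)ethanol | C[Si](C)(C)CCO | starting material
27 | 2-(trimethylsilyl)ethyl but-2-ynoate | CC#CC(=O)OCC[Si](C)(C)C | intermediate
28 | [(2S)-2-methyl-3-(triethylsilyloxy)propyl]magnesium bromide | CC[Si](CC)(CC)OC[C@H](C)C[Mg]Br | intermediate
29 | [(2S)-2-methyl-3-(triethylsilyloxy)propyl]copper (monovalent copper, MgBr2 complex) | CC[Si](CC)(CC)OC[C@H](C)C[Cu] | intermediate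
30 | 2-(trimethylsilyl)ethyl (2E,5R)-3,5-dimethyl-6-(triethylsilyloxy)hex-2-enoate | CC[Si](CC)(CC)OC[C@H](C)C/C(C)=C/C(=O)OCC[Si](C)(C)C | intermediate
31 | 2-(trimethylsilyl)ethyl (2E,5R)-3,5-dimethyl-6-oxohex-2-enoate | O=C[C@H](C)C/C(C)=C/C(=O)OCC[Si](C)(C)C | intermediate
32 | 2-(trimethylsilyl)ethyl (2E,5R,6R,7S)-6-hydroxy-3,5,7-trimethylnona-2,8-dienoate | C=C[C@H](C)[C@H](O)[C@H](C)C/C(C)=C/C(=O)OCC[Si](C)(C)C | intermediate
33 | 2-(trimethylsilyl)ethyl (2E,5R,6R,7S)-3,5,7-trimethyl-6-(triethylsilyloxy)nona-2,8-dienoate | C=C[C@H](C)[C@H](O[Si](CC)(CC)CC)[C@H](C)C/C(C)=C/C(=O)OCC[Si](C)(C)C | intermediate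
34 | 1,2,4-trioxolane (ozonide) of the terminal olefin of 33 | C1OOC(O1)[C@H](C)[C@H](O[Si](CC)(CC)CC)[C@H](C)C/C(C)=C/C(=O)OCC[Si](C)(C)C | intermediate
35 | 2-(trimethylsilyl)ethyl (2E,5R,6R,7R)-3,5,7-trimethyl-8-oxo-6-(triethylsilyloxy)oct-2-enoate | O=C[C@H](C)[C@H](O[Si](CC)(CC)CC)[C@H](C)C/C(C)=C/C(=O)OCC[Si](C)(C)C | intermediate
36 | but-3-enoic acid | C=CCC(=O)O | starting material
37 | (R)-4-benzyloxazolidin-2-one | O=C1N[C@H](Cc2ccccc2)CO1 | starting material
38 | but-3-enoic pivalic anhydride | C=CCC(=O)OC(=O)C(C)(C)C | intermediate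
39 | (R)-4-benzyl-3-(but-3-enoyl)oxazolidin-2-one | C=CCC(=O)N1[C@H](Cc2ccccc2)COC1=O | intermediate
40 | methacrolein | C=C(C)C=O | starting material
41 | (R)-4-benzyl-3-[(3E)-4-methyl-5-oxopent-3-enoyl]oxazolidin-2-one | O=C/C(C)=C/CC(=O)N1[C@H](Cc2ccccc2)COC1=O | intermediate
42 | (R)-4-benzyl-3-[(3E,5E)-6-iodo-4-methylhexa-3,5-dienoyl]oxazolidin-2-one | I/C=C/C(C)=C/CC(=O)N1[C@H](Cc2ccccc2)COC1=O | intermediate
43 | dibutylboron (Z)-enolate of 42 | CCCCB(CCCC)O/C(=C\C=C(C)\C=C\I)N1[C@H](Cc2ccccc2)COC1=O | intermediate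
44 | 2-(trimethylsilyl)ethyl (2E,5R,6R,7S,8S,9R)-10-[(R)-4-benzyl-2-oxooxazolidin-3-yl]-8-hydroxy-9-[(1E,3E)-4-iodo-2-methylbuta-1,3-dien-1-yl]-3,5,7-trimethyl-10-oxo-6-(triethylsilyloxy)dec-2-enoate | O=C1OC[C@@H](Cc2ccccc2)N1C(=O)[C@H](/C=C(C)/C=C/I)[C@@H](O)[C@H](C)[C@H](O[Si](CC)(CC)CC)[C@H](C)C/C(C)=C/C(=O)OCC[Si](C)(C)C | intermediate
45 | 2-(trimethylsilyl)ethyl (2E,5R,6R,7S,8R,9S,10E,12E)-8-hydroxy-9-(hydroxymethyl)-13-iodo-3,5,7,11-tetramethyl-6-(triethylsilyloxy)trideca-2,10,12-trienoate | OC[C@H](/C=C(C)/C=C/I)[C@@H](O)[C@H](C)[C@H](O[Si](CC)(CC)CC)[C@H](C)C/C(C)=C/C(=O)OCC[Si](C)(C)C | intermediate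
46 | 2-(trimethylsilyl)ethyl (2E,5R,6R,7S,8R,9S,10E,12E)-9-{[(tert-butyldimethylsilyl)oxy]methyl}-8-hydroxy-13-iodo-3,5,7,11-tetramethyl-6-(triethylsilyloxy)trideca-2,10,12-trienoate | CC(C)(C)[Si](C)(C)OC[C@H](/C=C(C)/C=C/I)[C@@H](O)[C@H](C)[C@H](O[Si](CC)(CC)CC)[C@H](C)C/C(C)=C/C(=O)OCC[Si](C)(C)C | intermediate
47 | 2-(trimethylsilyl)ethyl (2E,5R,6R,7R,9S,10E,12E)-9-{[(tert-butyldimethylsilyl)oxy]methyl}-13-iodo-3,5,7,11-tetramethyl-8-oxo-6-(triethylsilyloxy)trideca-2,10,12-trienoate | CC(C)(C)[Si](C)(C)OC[C@H](/C=C(C)/C=C/I)C(=O)[C@H](C)[C@H](O[Si](CC)(CC)CC)[C@H](C)C/C(C)=C/C(=O)OCC[Si](C)(C)C | intermediate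
48 | {(2R,3Z,5E)-2,4-dimethyl-6-[(2R,3S)-3-methyl-6-oxo-3,6-dihydro-2H-pyran-2-yl]hexa-3,5-dien-1-yl}zinc iodide | CC(=C/[C@@H](C)C[Zn]I)/C=C/[C@H]1OC(=O)C=C[C@@H]1C | intermediate
49 | 2-(trimethylsilyl)ethyl (2E,5R,6R,7R,9S,10E,12E,15S,16Z,18E)-9-{[(tert-butyldimethylsilyl)oxy]methyl}-3,5,7,11,15,17-hexamethyl-19-[(2R,3S)-3-methyl-6-oxo-3,6-dihydro-2H-pyran-2-yl]-8-oxo-6-(triethylsilyloxy)nonadeca-2,10,12,16,18-pentaenoate | CC(=C/[C@@H](C)C/C=C/C(C)=C/[C@@H](CO[Si](C)(C)C(C)(C)C)C(=O)[C@H](C)[C@H](O[Si](CC)(CC)CC)[C@H](C)C/C(C)=C/C(=O)OCC[Si](C)(C)C)/C=C/[C@H]1OC(=O)C=C[C@@H]1C | intermediate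
50 | (2E,5R,6R,7R,9S,10E,12E,15S,16Z,18E)-6-hydroxy-9-(hydroxymethyl)-3,5,7,11,15,17-hexamethyl-19-[(2R,3S)-3-methyl-6-oxo-3,6-dihydro-2H-pyran-2-yl]-8-oxononadeca-2,10,12,16,18-pentaenoic acid | CC(=C/[C@@H](C)C/C=C/C(C)=C/[C@@H](CO)C(=O)[C@H](C)[C@H](O)[C@H](C)C/C(C)=C/C(=O)O)/C=C/[C@H]1OC(=O)C=C[C@@H]1C | target

Total step count: 29. Longest linear sequence: 14 steps (steps 1–9, 11–13, 28 and 29).

Steps most likely to fail

Step 28. Zinc insertion passes through a homoallylic radical at C11 that could scramble the neighbouring Z-diene or rearrange before it is trapped. Zerovalent palladium could also ionise the dienylic C5–O bond of the lactone once the alkenyl iodide runs low. The fallback masks the lactone and makes the organometallic by halogen–lithium exchange instead. It sets out from 22: iBu2AlH at −78 °C gives the lactol (5S,6R)-6-[(1E,3Z,5R)-6-iodo-3,5-dimethylhexa-1,3-dien-1-yl]-5-methyl-5,6-dihydro-2H-pyran-2-ol F1. Propan-2-ol with pyridinium p-toluenesulfonate converts it into the isopropyl acetal F2. tBuLi (2 equiv, Et2O, −78 °C) gives the alkyllithium F3, and ZnCl2 turns it into the alkylzinc chloride F4. Coupling with 47 under PdCl2(dppf) gives the coupled isopropyl acetal F5. Pyridinium p-toluenesulfonate in wet acetone at 0 °C frees the coupled lactol F6, and MnO2 oxidises this allylic lactol to the lactone, returning to the route at 49.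

Step 29. The fluoride source is basic enough that, once the C19 oxygen is freed, retro-aldol cleavage of C18–C19, epimerisation at C16 or β-elimination of the C16 oxymethyl group could compete with deprotection. The fallback removes the need for an ester cleavage by bringing C24 in at the alcohol level and oxidising it last under neutral conditions. It sets out from 45: iBu2AlH reduces the ester to the triol with a C24 allylic alcohol F7. TBSCl (2.2 equiv) and imidazole protect both primary hydroxyls to give the bis-silyl ether F8, and Dess–Martin periodinane gives the C17 ketone F9. Negishi coupling with zinc reagent 48, as in step 28, gives the coupled product F10. HF·pyridine buffered with pyridine in THF removes all silyl ethers to give the C24 alcohol F11. MnO2 oxidises only the allylic alcohol to the C24 enal F12, and NaClO2 with NaH2PO4 and 2-methylbut-2-ene gives the acid, returning to the route at 50.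

Step 18. Facial selectivity may be insufficient, because the reagent has to override the Felkin preference of the α-methyl aldehyde to reach the anti,anti triad. The fallback replaces crotylboration by Marshall propargylation, where the axial chirality of an allenylzinc fixes C18 and the cyclic transition state fixes the anti carbinol. It sets out from 31. (R)-But-3-yn-2-ol is mesylated (MeSO2Cl, Et3N, CH2Cl2, −78 °C) to (R)-but-3-yn-2-yl methanesulfonate F13. Pd(OAc)2 (5 mol %), PPh3 and Et2Zn (3 equiv) in THF at −78 → −20 °C convert it, by anti oxidative addition and transmetalation, into the allenylzinc (aS)-buta-1,2-dien-1-yl(ethyl)zinc F14. This adds to 31 on the zinc-bearing face to give the anti homopropargylic alcohol 2-(trimethylsilyl)ethyl (2E,5R,6R,7S)-6-hydroxy-3,5,7-trimethylnon-2-en-8-ynoate F15. Semi-hydrogenation (H2, Pd on CaCO3 poisoned with Pb(OAc)2, quinoline, EtOAc) reduces the alkyne to the vinyl group, returning to the route at 32.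

Further compounds
F1 | step 28 | (5S,6R)-6-[(1E,3Z,5R)-6-iodo-3,5-dimethylhexa-1,3-dien-1-yl]-5-methyl-5,6-dihydro-2H-pyran-2-ol | CC(=C/[C@@H](C)CI)/C=C/[C@H]1OC(O)C=C[C@@H]1C
F2 | step 28 | (2R,3S)-2-[(1E,3Z,5R)-6-iodo-3,5-dimethylhexa-1,3-dien-1-yl]-3-methyl-6-(propan-2-yloxy)-3,6-dihydro-2H-pyran | CC(=C/[C@@H](C)CI)/C=C/[C@H]1OC(OC(C)C)C=C[C@@H]1C
F3 | step 28 | alkyllithium from F2 (C11–Li) | CC(=C/[C@@H](C)C[Li])/C=C/[C@H]1OC(OC(C)C)C=C[C@@H]1C
F4 | step 28 | alkylzinc chloride from F3 (C11–ZnCl) | CC(=C/[C@@H](C)C[Zn]Cl)/C=C/[C@H]1OC(OC(C)C)C=C[C@@H]1C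
F5 | step 28 | isopropyl lactol acetal of 49 | CC(=C/[C@@H](C)C/C=C/C(C)=C/[C@@H](CO[Si](C)(C)C(C)(C)C)C(=O)[C@H](C)[C@H](O[Si](CC)(CC)CC)[C@H](C)C/C(C)=C/C(=O)OCC[Si](C)(C)C)/C=C/[C@H]1OC(OC(C)C)C=C[C@@H]1C
F6 | step 28 | lactol of 49 | CC(=C/[C@@H](C)C/C=C/C(C)=C/[C@@H](CO[Si](C)(C)C(C)(C)C)C(=O)[C@H](C)[C@H](O[Si](CC)(CC)CC)[C@H](C)C/C(C)=C/C(=O)OCC[Si](C)(C)C)/C=C/[C@H]1OC(O)C=C[C@@H]1C
F7 | step 29 | triol from 45 with the C24 ester reduced to the allylic alcohol | OC[C@H](/C=C(C)/C=C/I)[C@@H](O)[C@H](C)[C@H](O[Si](CC)(CC)CC)[C@H](C)C/C(C)=C/CO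
F8 | step 29 | bis(tert-butyldimethylsilyl) ether of F7 at both primary hydroxyls | CC(C)(C)[Si](C)(C)OC[C@H](/C=C(C)/C=C/I)[C@@H](O)[C@H](C)[C@H](O[Si](CC)(CC)CC)[C@H](C)C/C(C)=C/CO[Si](C)(C)C(C)(C)C
F9 | step 29 | C17 ketone from F8 | CC(C)(C)[Si](C)(C)OC[C@H](/C=C(C)/C=C/I)C(=O)[C@H](C)[C@H](O[Si](CC)(CC)CC)[C@H](C)C/C(C)=C/CO[Si](C)(C)C(C)(C)C
F10 | step 29 | coupling product of F9 and 48 (C24 silyl ether) | CC(=C/[C@@H](C)C/C=C/C(C)=C/[C@@H](CO[Si](C)(C)C(C)(C)C)C(=O)[C@H](C)[C@H](O[Si](CC)(CC)CC)[C@H](C)C/C(C)=C/CO[Si](C)(C)C(C)(C)C)/C=C/[C@H]1OC(=O)C=C[C@@H]1C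
F11 | step 29 | C24 primary alcohol corresponding to 50 | CC(=C/[C@@H](C)C/C=C/C(C)=C/[C@@H](CO)C(=O)[C@H](C)[C@H](O)[C@H](C)C/C(C)=C/CO)/C=C/[C@H]1OC(=O)C=C[C@@H]1C
F12 | step 29 | C24 aldehyde corresponding to 50 | CC(=C/[C@@H](C)C/C=C/C(C)=C/[C@@H](CO)C(=O)[C@H](C)[C@H](O)[C@H](C)C/C(C)=C/C=O)/C=C/[C@H]1OC(=O)C=C[C@@H]1C
F13 | step 18 | (R)-but-3-yn-2-yl methanesulfonate | C#C[C@@H](C)OS(C)(=O)=O
F14 | step 18 | (aS)-buta-1,2-dien-1-yl(ethyl)zinc | CC[Zn]C=C=CC
F15 | step 18 | 2-(trimethylsilyl)ethyl (2E,5R,6R,7S)-6-hydroxy-3,5,7-trimethylnon-2-en-8-ynoate | C#C[C@H](C)[C@H](O)[C@H](C)C/C(C)=C/C(=O)OCC[Si](C)(C)C
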